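**Retrosynthetic overview**
- The diene C3'=C4' bond is made last: vinylogous aldol condensation of a 3-methylisocoumarin (fragment A) with a tetrahydrofuranyl enal (fragment B), then one global desilylation.
- Fragment A: benzene ring first (self-condensation of methyl acetoacetate to methyl orsellinate, then chlorination), pyranone ring second (lateral acylation of the ortho-toluate, acid enol-lactonisation).
- Fragment B: the tetrahydrofuran ring comes from a one-carbon ring expansion of (R)-β-butyrolactone with ethyl diazoacetate (oxetan-2-one → 3-oxotetrahydrofuran-2-carboxylate); the lactone stereocentre becomes C5.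
- C2 and C3 are set together by face-selective cis-hydrogenation of the derived silyl enol ether (new step); ester → aldehyde → (E)-enal by Wittig reaction.
- Ring order: benzene, then pyranone (fragment A); tetrahydrofuran (fragment B) in parallel; the fragments are joined in the penultimate step.

Assumption: the four numbered starting materials (1, 6, 9, 10) are bought, 9 as the (R)-enantiomer; bases, silylating agents, the Wittig ylide and catalysts are treated as reagents.

**Step 1**
Reactants: 1 methyl acetoacetate (2 equiv)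
Product: 3 methyl 2,4-dihydroxy-6-methylbenzoate (methyl orsellinate), via triketo ester 2 (not isolated)
Conditions: NaH (1.0 equiv), THF, 0 °C; n-BuLi (1.0 equiv), −78 °C → rt, then reflux; aq. HCl
Reagents that add atoms: none
Why: Claisen self-condensation of the acetoacetate dianion gives 2, whose C2 attacks the C7 ketone (intramolecular aldol) and the adduct dehydrates and enolises to the resorcylate (polyketide-type aromatisation).

**Step 2**
Reactants: 3 methyl 2,4-dihydroxy-6-methylbenzoate
Product: 4 methyl 3-chloro-4,6-dihydroxy-2-methylbenzoate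
Conditions: SO2Cl2 (1.05 equiv), Et2O, 0 °C → rt
Reagents that add atoms: sulfuryl chloride, O=S(=O)(Cl)Cl
Why: Electrophilic aromatic chlorination goes to the ring position next to the methyl group (para to the ester-chelated hydroxyl, ortho to the free one), as is usual for orsellinates; minor regioisomer and dichloride are removed by crystallisation.

**Step 3**
Reactants: 4 methyl 3-chloro-4,6-dihydroxy-2-methylbenzoate
Product: 5 methyl 3-chloro-2-methyl-4,6-bis(triisopropylsilyloxy)benzoate
Conditions: i-Pr3SiOTf (2.4 equiv), 2,6-lutidine, CH2Cl2, 0 °C → rt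
Reagents that add atoms: triisopropylsilyl trifluoromethanesulfonate, CC(C)[Si](C(C)C)(C(C)C)OS(=O)(=O)C(F)(F)F
Why: O-silylation of both phenols (the silyl triflate overcomes the hydrogen-bonded ortho-hydroxy ester) gives bulky aryl silyl ethers that tolerate amide bases and acid and are removed by fluoride at the end.

**Step 4**
Reactants: 5 methyl 3-chloro-2-methyl-4,6-bis(triisopropylsilyloxy)benzoate; 6 N-methoxy-N-methylacetamide
Product: 8 5-chloro-3-methyl-6,8-bis(triisopropylsilyloxy)-1H-isochromen-1-one, via keto ester 7 (not isolated)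
Conditions: LiN(i-Pr)2 (1.2 equiv), THF, −78 °C; 6; AcOH quench; then CF3CO2H, CH2Cl2, 0 °C → rt
Reagents that add atoms: none
Why: Lateral lithiation of the ortho-toluate and C-acylation by the Weinreb amide (stable chelate, no over-addition) give methyl ketone 7, whose enol lactonises onto the neighbouring ester under acid with loss of methanol (toluate-anion isocoumarin synthesis).

**Step 5**
Reactants: 9 (R)-β-butyrolactone [(R)-4-methyloxetan-2-one]; 10 ethyl diazoacetate
Product: 12 ethyl (5R)-5-methyl-3-oxotetrahydrofuran-2-carboxylate (C2 epimers plus enol form), via diazo hydroxy keto ester 11 (not isolated)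
Conditions: LiN(i-Pr)2, 10, THF, −78 °C; 9, −78 °C; AcOH quench, extractive work-up; then Rh2(OAc)4 (1 mol %), CH2Cl2, rt
Reagents that add atoms: none
Why: One-carbon ring expansion of the four-membered lactone: lithiated diazoacetate attacks the strained acyl carbon (acyl C–O cleavage, stereocentre untouched) and the rhodium carbenoid of 11 inserts into the freed O–H, so the ring oxygen ends up on the inserted carbon (net 1,2-shift of oxygen; diazo ester C-acylation followed by carbenoid O–H insertion).

**Step 6**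
Reactants: 12 ethyl (5R)-5-methyl-3-oxotetrahydrofuran-2-carboxylate
Product: 13 ethyl (5R)-3-(tert-butyldimethylsilyloxy)-5-methyl-4,5-dihydrofuran-2-carboxylate
Conditions: t-BuMe2SiOTf (1.2 equiv), Et3N, CH2Cl2, 0 °C
Reagents that add atoms: tert-butyldimethylsilyl trifluoromethanesulfonate, CC(C)(C)[Si](C)(C)OS(=O)(=O)C(F)(F)F
Why: Soft enolisation and O-silylation of the β-keto ester toward its acidic C2–H gives the ester-conjugated silyl enol ether, which erases the labile C2 centre and installs the later hydroxyl protecting group (silyl enol ether formation).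

**Step 7**
Reactants: 13 ethyl (5R)-3-(tert-butyldimethylsilyloxy)-5-methyl-4,5-dihydrofuran-2-carboxylate
Product: 14 ethyl (2R,3S,5R)-3-(tert-butyldimethylsilyloxy)-5-methyltetrahydrofuran-2-carboxylate
Conditions: H2 (50 bar), 5% Rh/Al2O3, EtOAc, rt
Reagents that add atoms: none
Why: Proposed new method: heterogeneous cis-hydrogenation of a tetrasubstituted, captodative 3-silyloxy-4,5-dihydrofuran-2-carboxylate, a substrate class on which it has not been shown; both hydrogens are delivered from the metal surface to the face of the nearly flat ring opposite the C5 methyl, so C2–H and C3–H form cis to each other and trans to the methyl, which places ester, silyloxy and methyl all cis (2R,3S) in one operation; rhodium is chosen because it isomerises enol ethers little and does not hydrogenolyse the vinylic C–O bond; the closest known reactions are the all-cis hydrogenation of substituted furans over rhodium and the syn-hydrogenation of β-acyloxy- and β-amido-acrylates.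

**Step 8**
Reactants: 14 ethyl (2R,3S,5R)-3-(tert-butyldimethylsilyloxy)-5-methyltetrahydrofuran-2-carboxylate
Product: 15 (2R,3S,5R)-3-(tert-butyldimethylsilyloxy)-5-methyltetrahydrofuran-2-carbaldehyde
Conditions: i-Bu2AlH (1.1 equiv), CH2Cl2, −78 °C; aq. potassium sodium tartrate
Reagents that add atoms: none
Why: Partial hydride reduction of the α-alkoxy ester; the chelated aluminium hemiacetal survives at −78 °C and releases the aldehyde only on work-up, without epimerisation at C2.

**Step 9**
Reactants: 15 (2R,3S,5R)-3-(tert-butyldimethylsilyloxy)-5-methyltetrahydrofuran-2-carbaldehyde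
Product: 16 (2E)-3-[(2S,3S,5R)-3-(tert-butyldimethylsilyloxy)-5-methyltetrahydrofuran-2-yl]prop-2-enal
Conditions: Ph3P=CHCHO (1.5 equiv), toluene, 60 °C
Reagents that add atoms: (triphenylphosphoranylidene)acetaldehyde, O=CC=P(c1ccccc1)(c1ccccc1)c1ccccc1
Why: Wittig olefination with the stabilised formyl ylide is E-selective and too weakly basic to epimerise the α-alkoxy centre.

**Step 10**
Reactants: 8 5-chloro-3-methyl-6,8-bis(triisopropylsilyloxy)-1H-isochromen-1-one; 16 (2E)-3-[(2S,3S,5R)-3-(tert-butyldimethylsilyloxy)-5-methyltetrahydrofuran-2-yl]prop-2-enal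
Product: 19 5-chloro-3-[(1E,3E)-4-[(2S,3S,5R)-3-(tert-butyldimethylsilyloxy)-5-methyltetrahydrofuran-2-yl]buta-1,3-dien-1-yl]-6,8-bis(triisopropylsilyloxy)-1H-isochromen-1-one, via aldol adduct 17 (not isolated), via allylic mesylate 18 (not isolated)
Conditions: LiN(i-Pr)2 (1.1 equiv), 8, THF, −78 °C; 16, −78 °C; MeSO2Cl (2.5 equiv), −78 → 0 °C; DBU, 0 °C → rt
Reagents that add atoms: none
Why: Deprotonation of the 3-methyl group gives an extended enolate (benzo analogue of a 6-methyl-2-pyranone anion) that adds 1,2 to the enal through its exocyclic carbon (C4 is shielded by the peri chlorine), and mesylation followed by base elimination toward the acidic CH2 gives the conjugated (E,E)-diene (vinylogous aldol condensation).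

**Step 11**
Reactants: 19 tris-silylated diene
Product: 20 5-chloro-6,8-dihydroxy-3-[(1E,3E)-4-[(2S,3S,5R)-3-hydroxy-5-methyltetrahydrofuran-2-yl]buta-1,3-dien-1-yl]-1H-isochromen-1-one (CNP0086741.3)
Conditions: n-Bu4NF (4 equiv), AcOH (4 equiv), THF, 0 °C → rt
Reagents that add atoms: none
Why: Fluoride cleaves the two aryl silyl ethers and the secondary alkyl silyl ether in one operation, and the acetic acid buffer protects the enol lactone and the allylic ether (global desilylation).

**Compound list**
1 | methyl acetoacetate | CC(=O)CC(=O)OC | starting material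
2 | methyl 3,5,7-trioxooctanoate | CC(=O)CC(=O)CC(=O)CC(=O)OC | intermediate
3 | methyl 2,4-dihydroxy-6-methylbenzoate | COC(=O)c1c(C)cc(O)cc1O | intermediate
4 | methyl 3-chloro-4,6-dihydroxy-2-methylbenzoate | COC(=O)c1c(C)c(Cl)c(O)cc1O | intermediate
5 | methyl 3-chloro-2-methyl-4,6-bis(triisopropylsilyloxy)benzoate | COC(=O)c1c(C)c(Cl)c(O[Si](C(C)C)(C(C)C)C(C)C)cc1O[Si](C(C)C)(C(C)C)C(C)C | intermediate
6 | N-methoxy-N-methylacetamide | CC(=O)N(C)OC | starting material
7 | methyl 3-chloro-2-(2-oxopropyl)-4,6-bis(triisopropylsilyloxy)benzoate | COC(=O)c1c(CC(C)=O)c(Cl)c(O[Si](C(C)C)(C(C)C)C(C)C)cc1O[Si](C(C)C)(C(C)C)C(C)C | intermediate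
8 | 5-chloro-3-methyl-6,8-bis(triisopropylsilyloxy)-1H-isochromen-1-one | Cc1cc2c(Cl)c(O[Si](C(C)C)(C(C)C)C(C)C)cc(O[Si](C(C)C)(C(C)C)C(C)C)c2c(=O)o1 | intermediate
9 | (R)-β-butyrolactone | C[C@@H]1CC(=O)O1 | starting material
10 | ethyl diazoacetate | CCOC(=O)C=[N+]=[N-] | starting material
11 | ethyl (5R)-2-diazo-5-hydroxy-3-oxohexanoate | C[C@@H](O)CC(=O)C(=[N+]=[N-])C(=O)OCC | intermediate
12 | ethyl (5R)-5-methyl-3-oxotetrahydrofuran-2-carboxylate | C[C@@H]1CC(=O)C(C(=O)OCC)O1 | intermediate
13 | ethyl (5R)-3-(tert-butyldimethylsilyloxy)-5-methyl-4,5-dihydrofuran-2-carboxylate | C[C@@H]1CC(O[Si](C)(C)C(C)(C)C)=C(C(=O)OCC)O1 | intermediate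
14 | ethyl (2R,3S,5R)-3-(tert-butyldimethylsilyloxy)-5-methyltetrahydrofuran-2-carboxylate | C[C@@H]1C[C@H](O[Si](C)(C)C(C)(C)C)[C@H](C(=O)OCC)O1 | intermediate
15 | (2R,3S,5R)-3-(tert-butyldimethylsilyloxy)-5-methyltetrahydrofuran-2-carbaldehyde | C[C@@H]1C[C@H](O[Si](C)(C)C(C)(C)C)[C@H](C=O)O1 | intermediate
16 | (2E)-3-[(2S,3S,5R)-3-(tert-butyldimethylsilyloxy)-5-methyltetrahydrofuran-2-yl]prop-2-enal | C[C@@H]1C[C@H](O[Si](C)(C)C(C)(C)C)[C@H](/C=C/C=O)O1 | intermediate
17 | 5-chloro-3-[(3E)-2-hydroxy-4-[(2S,3S,5R)-3-(tert-butyldimethylsilyloxy)-5-methyltetrahydrofuran-2-yl]but-3-en-1-yl]-6,8-bis(triisopropylsilyloxy)-1H-isochromen-1-one (carbinol epimers) | C[C@@H]1C[C@H](O[Si](C)(C)C(C)(C)C)[C@H](/C=C/C(O)Cc2cc3c(Cl)c(O[Si](C(C)C)(C(C)C)C(C)C)cc(O[Si](C(C)C)(C(C)C)C(C)C)c3c(=O)o2)O1 | intermediate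
18 | methanesulfonate of 17 | C[C@@H]1C[C@H](O[Si](C)(C)C(C)(C)C)[C@H](/C=C/C(OS(C)(=O)=O)Cc2cc3c(Cl)c(O[Si](C(C)C)(C(C)C)C(C)C)cc(O[Si](C(C)C)(C(C)C)C(C)C)c3c(=O)o2)O1 | intermediate
19 | 5-chloro-3-[(1E,3E)-4-[(2S,3S,5R)-3-(tert-butyldimethylsilyloxy)-5-methyltetrahydrofuran-2-yl]buta-1,3-dien-1-yl]-6,8-bis(triisopropylsilyloxy)-1H-isochromen-1-one | C[C@@H]1C[C@H](O[Si](C)(C)C(C)(C)C)[C@H](/C=C/C=C/c2cc3c(Cl)c(O[Si](C(C)C)(C(C)C)C(C)C)cc(O[Si](C(C)C)(C(C)C)C(C)C)c3c(=O)o2)O1 | intermediate
20 | 5-chloro-6,8-dihydroxy-3-[(1E,3E)-4-[(2S,3S,5R)-3-hydroxy-5-methyltetrahydrofuran-2-yl]buta-1,3-dien-1-yl]-1H-isochromen-1-one | C[C@@H]1C[C@H](O)[C@H](/C=C/C=C/c2cc3c(Cl)c(O)cc(O)c3c(=O)o2)O1 | target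

**Step count**
Total: 11 steps. Longest linear sequence: 7 steps (9 and 10 to 20, steps 5–11); the arene branch is 6 steps (steps 1–4, 10, 11). The target has three stereocentres, all cis on the tetrahydrofuran: C5 comes from 9, and C2 and C3 are set in step 7.

**Three steps most likely to fail**

The ring expansion of step 5 can fail at the acylation stage if lithiated 10 decomposes or attacks the alkyl carbon of 9. The fallback sets out from 9. Acyl opening with the lithium enolate of ethyl acetate (LiN(i-Pr)2, EtOAc, THF, −78 °C; Claisen-type) gives ethyl (5R)-5-hydroxy-3-oxohexanoate F1. Regitz diazo transfer (4-acetamidobenzenesulfonyl azide, Et3N, MeCN) then comes back to the route at 11, which Rh2(OAc)4 closes to 12 as before.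

The proposed hydrogenation of step 7 can fail through low turnover on the tetrasubstituted alkene, double-bond migration or weak facial control by the C5 methyl. The fallback uses known chemistry and sets out from 12. NaBH4 in MeOH at −40 °C reduces the epimerising β-keto ester from the face opposite the ester to give mainly ethyl (2R,3S,5R)-3-hydroxy-5-methyltetrahydrofuran-2-carboxylate F2, which is separated from minor diastereomers by chromatography. Silylation with t-BuMe2SiCl and imidazole in DMF comes back to the route at 14.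

The union of step 10 can fail through attack of the extended enolate at C4, conjugate addition to the enal, or E/Z mixtures on elimination. The fallback sets out from 5. Lateral lithiation and acylation with 2-chloro-N-methoxy-N-methylacetamide gives methyl 3-chloro-2-(3-chloro-2-oxopropyl)-4,6-bis(triisopropylsilyloxy)benzoate F3. CF3CO2H closes it to 5-chloro-3-(chloromethyl)-6,8-bis(triisopropylsilyloxy)-1H-isochromen-1-one F4. Arbuzov reaction with P(OEt)3 at 120 °C gives diethyl {[5-chloro-1-oxo-6,8-bis(triisopropylsilyloxy)-1H-isochromen-3-yl]methyl}phosphonate F5. Horner–Wadsworth–Emmons olefination of 16 (LiN(SiMe3)2, THF, −78 → 0 °C) comes back to the route at 19.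

**Further compounds**
F1 | step 5 | ethyl (5R)-5-hydroxy-3-oxohexanoate | C[C@@H](O)CC(=O)CC(=O)OCC
F2 | step 7 | ethyl (2R,3S,5R)-3-hydroxy-5-methyltetrahydrofuran-2-carboxylate | C[C@@H]1C[C@H](O)[C@H](C(=O)OCC)O1
F3 | step 10 | methyl 3-chloro-2-(3-chloro-2-oxopropyl)-4,6-bis(triisopropylsilyloxy)benzoate | COC(=O)c1c(CC(=O)CCl)c(Cl)c(O[Si](C(C)C)(C(C)C)C(C)C)cc1O[Si](C(C)C)(C(C)C)C(C)C
F4 | step 10 | 5-chloro-3-(chloromethyl)-6,8-bis(triisopropylsilyloxy)-1H-isochromen-1-one | ClCc1cc2c(Cl)c(O[Si](C(C)C)(C(C)C)C(C)C)cc(O[Si](C(C)C)(C(C)C)C(C)C)c2c(=O)o1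
F5 | step 10 | diethyl {[5-chloro-1-oxo-6,8-bis(triisopropylsilyloxy)-1H-isochromen-3-yl]methyl}phosphonate | CCOP(=O)(OCC)Cc1cc2c(Cl)c(O[Si](C(C)C)(C(C)C)C(C)C)cc(O[Si](C(C)C)(C(C)C)C(C)C)c2c(=O)o1
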